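**Plan**

- Numbering follows the isochromene: ring B is C1(H2)–O2–C3–C4–C4a–C8a, ring A is C4a–C5–C6–C7–C8–C8a. The retrosynthesis cuts, in this order, the C6–O aroyl bond, the O2–C3 bond of ring B, the two epoxide C–O bonds, the bond from the alkyne terminus to the propenyl carbon, and last C8–C8a and C4a–C5 of ring A.
- Enabling feature: the four-carbon arc C8–C7–C6–C5 of ring A bridges both ends of the tetrasubstituted C8a=C4a alkene. Ring A is therefore a cyclobutanone (C8, C7, C6, C5) opened at C8–C5 with two alkyne carbons (C8a, C4a) placed in the gap.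
- Forward order: cyclobutanone by Norrish–Yang photocyclisation, a silyl-capped 1,3-diyne by Cadiot–Chodkiewicz coupling, ring A by nickel-catalysed insertion, side chain by C-desilylation, Sonogashira coupling and epoxidation, ring B by 6-endo-dig addition of C1–OH to C3, orsellinate ester last.
- Stereochemistry: the cis C6/C7 oxygen pair comes from the photocyclisation (relative) and a lipase resolution (absolute). The trans-epoxide comes from a catalyst-controlled Shi epoxidation of the E-enyne.
- The epoxide is made after the nickel step because a propargylic epoxide would probably be ionised by zerovalent nickel. The triisopropylsilyl cap keeps the second alkyne out of the insertion.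

Key step: step 8

Abbreviations: TBS = tert-butyldimethylsilyl, TIPS = triisopropylsilyl.

Assumption: the lipase is taken to follow its usual preference for the secondary carbinol enantiomer whose larger substituent is the oxygenated quaternary carbon, so that the wanted (2R,3R)-enantiomer is the one deacetylated; (bromoethynyl)triisopropylsilane and (E)-1-bromopropene are taken as purchased.

**Route**

Step 1
Reactants: 1 pent-3-yn-1-ol
Product: 2 pent-3-yn-1-yl acetate
Conditions: Ac2O, pyridine, DMAP (cat.), CH2Cl2, 0 °C to rt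
Reagents that add atoms: acetic anhydride, CC(=O)OC(C)=O
Why: DMAP-catalysed acetylation of a primary alcohol; the acetate is the group the lipase later recognises and it survives oxidation and irradiation.

Step 2
Reactants: 2 pent-3-yn-1-yl acetate
Product: 3 3,4-dioxopentyl acetate
Conditions: RuO2·xH2O (2 mol%), NaIO4, EtOAc/MeCN/H2O, 0 °C
Reagents that add atoms: sodium periodate NaIO4, [Na+].[O-]I(=O)(=O)=O
Why: RuO4 generated in the flask oxidises internal dialkyl alkynes to 1,2-diketones (alkyne-to-dione oxidation), and a short, cold, neutral run should avoid over-cleavage and beta-elimination of the acetate.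

Step 3
Reactants: 3 3,4-dioxopentyl acetate
Product: 4 rac-(1R,2R)-2-hydroxy-2-methyl-3-oxocyclobutyl acetate
Conditions: hν (blue LEDs, ca. 450 nm), degassed benzene (dilute), rt; minor trans isomer removed by chromatography
Reagents that add atoms: none
Why: Norrish–Yang photocyclisation, in which the excited dione abstracts a hydrogen from the acetoxy-bearing carbon through a six-membered transition state and the 1,4-biradical closes to the 2-hydroxycyclobutanone; the acetoxy group should settle trans to the larger methyl and within hydrogen-bond reach of the new hydroxyl, which sets the cis oxygen pair (later C6/C7) in racemic form, and visible light does not excite the product ketone.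

Step 4
Reactants: 4 rac-(1R,2R)-2-hydroxy-2-methyl-3-oxocyclobutyl acetate
Product: 5 (2R,3R)-2,3-dihydroxy-2-methylcyclobutan-1-one
Conditions: immobilised Candida antarctica lipase B, n-BuOH, MTBE, 30 °C, stopped near half conversion; diol separated from unreacted (1S,2S)-acetate by chromatography
Reagents that add atoms: none
Why: lipase-catalysed kinetic resolution by enantioselective transesterification of a secondary acetate, in which the enantiomer with the R carbinol centre should be deacetylated faster; this fixes the absolute configuration of the future C6 and, through the cis relationship, of C7.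

Step 5
Reactants: 5 (2R,3R)-2,3-dihydroxy-2-methylcyclobutan-1-one
Product: 6 (2R,3R)-2,3-bis[(tert-butyldimethylsilyl)oxy]-2-methylcyclobutan-1-one
Conditions: TBSOTf, 2,6-lutidine, CH2Cl2, −78 to 0 °C
Reagents that add atoms: tert-butyldimethylsilyl trifluoromethanesulfonate, CC(C)(C)[Si](C)(C)OS(=O)(=O)C(F)(F)F
Why: silyl triflate silylation covers the secondary and the hindered tertiary hydroxyl in one operation, and silyl ethers are poor leaving groups beta to nickel that later fall to fluoride.

Step 6
Reactants: 7 prop-2-yn-1-ol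
Product: 8 tert-butyldimethyl(prop-2-yn-1-yloxy)silane
Conditions: TBSCl, imidazole, CH2Cl2, 0 °C to rt
Reagents that add atoms: tert-butyldimethylsilyl chloride, CC(C)(C)[Si](C)(C)Cl
Why: standard imidazole-promoted silylation of a primary alcohol, giving an ether stable to the aqueous amine of the next step.

Step 7
Reactants: 8 tert-butyldimethyl(prop-2-yn-1-yloxy)silane; 9 (bromoethynyl)triisopropylsilane
Product: 10 tert-butyldimethyl{[5-(triisopropylsilyl)penta-2,4-diyn-1-yl]oxy}silane
Conditions: CuCl (5 mol%), NH2OH·HCl, n-BuNH2 (30% aq.), Et2O, 0 °C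
Reagents that add atoms: none
Why: Cadiot–Chodkiewicz coupling of a terminal alkyne with a 1-bromoalkyne, in which hydroxylamine keeps copper monovalent so that homocoupling stays low, and the bulky silyl group stabilises the bromoalkyne.

Step 8
Reactants: 6 (2R,3R)-2,3-bis[(tert-butyldimethylsilyl)oxy]-2-methylcyclobutan-1-one; 10 tert-butyldimethyl{[5-(triisopropylsilyl)penta-2,4-diyn-1-yl]oxy}silane
Product: 11 (5R,6R)-5,6-bis[(tert-butyldimethylsilyl)oxy]-2-{[(tert-butyldimethylsilyl)oxy]methyl}-6-methyl-3-[(triisopropylsilyl)ethynyl]cyclohex-2-en-1-one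
Conditions: Ni(cod)2 (10 mol%), PCy3 (20 mol%), toluene, 100 °C, slow addition of 10
Reagents that add atoms: none
Why: Zerovalent nickel binds the unsilylated alkyne of 10 and the ketone of 6 and couples them oxidatively to an oxanickelacyclopentene (C8–C8a formed, nickel on C4a), strain-driven beta-carbon elimination then breaks C8–C5 to give a seven-membered nickelacycle, and C(sp2)–C(sp3) reductive elimination joins C4a to C5. The closest known reaction is the Ni(cod)2/PCy3-catalysed intermolecular insertion of internal alkynes into cyclobutanones, which gives cyclohex-2-enones. Ring A therefore arises by two-carbon ring expansion of the four-membered ring (formal [4+2]) and not by an endo or exo cyclisation onto the tetrasubstituted alkene. No stereocentre is formed, and C6 and C7 are carried over unchanged from 6 because C7 is quaternary and C6 is not alpha to the ketone. Three selectivities are needed: the conjugating alkynyl substituent should sit next to nickel so that the CH2OTBS carbon bonds to C8 (as conjugated enynes and diynes do in nickel oxidative cyclisations), the TIPS cap should shield the second alkyne, and the unhindered methylene C5 rather than the quaternary, oxygenated C7 should migrate to nickel. The siloxy group at C6 is a poor leaving group, which should hold back beta-oxygen elimination from the alkylnickel intermediate, and slow addition of 10 should limit diyne oligomerisation.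

Step 9
Reactants: 11 (5R,6R)-5,6-bis[(tert-butyldimethylsilyl)oxy]-2-{[(tert-butyldimethylsilyl)oxy]methyl}-6-methyl-3-[(triisopropylsilyl)ethynyl]cyclohex-2-en-1-one
Product: 13 (5R,6R)-5,6-bis[(tert-butyldimethylsilyl)oxy]-2-{[(tert-butyldimethylsilyl)oxy]methyl}-3-ethynyl-6-methylcyclohex-2-en-1-one, via silver acetylide 12 (not isolated)
Conditions: AgF, MeOH/THF, rt, dark; then 1 M HCl, 0 °C, brief
Reagents that add atoms: none
Why: silver-mediated protodesilylation of a C(sp)–Si bond, in which fluoride attacks the silicon of the silver-bound alkyne to give the silver acetylide and dilute acid protonates it, whereas the O-silyl ethers are not activated by silver and should survive the short exposure.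

Step 10
Reactants: 13 (5R,6R)-5,6-bis[(tert-butyldimethylsilyl)oxy]-2-{[(tert-butyldimethylsilyl)oxy]methyl}-3-ethynyl-6-methylcyclohex-2-en-1-one; 14 (E)-1-bromoprop-1-ene
Product: 15 (5R,6R)-5,6-bis[(tert-butyldimethylsilyl)oxy]-2-{[(tert-butyldimethylsilyl)oxy]methyl}-6-methyl-3-[(3E)-pent-3-en-1-yn-1-yl]cyclohex-2-en-1-one
Conditions: Pd(PPh3)4 (5 mol%), CuI (10 mol%), Et3N, THF, rt, excess 14
Reagents that add atoms: none
Why: Sonogashira coupling of a terminal alkyne with an alkenyl bromide proceeds with retention of the E geometry, and a tertiary amine base avoids conjugate addition to the electron-poor enyne.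

Step 11
Reactants: 15 (5R,6R)-5,6-bis[(tert-butyldimethylsilyl)oxy]-2-{[(tert-butyldimethylsilyl)oxy]methyl}-6-methyl-3-[(3E)-pent-3-en-1-yn-1-yl]cyclohex-2-en-1-one
Product: 16 (5R,6R)-5,6-bis[(tert-butyldimethylsilyl)oxy]-2-{[(tert-butyldimethylsilyl)oxy]methyl}-6-methyl-3-{[(2R,3R)-3-methyloxiran-2-yl]ethynyl}cyclohex-2-en-1-one
Conditions: 1,2:4,5-di-O-isopropylidene-β-D-erythro-2,3-hexodiulo-2,6-pyranose (30 mol%), KHSO5 (as 2KHSO5·KHSO4·K2SO4), K2CO3, Bu4NHSO4, MeCN/dimethoxymethane/aq. Na2B4O7 buffer, 0 °C
Reagents that add atoms: potassium peroxymonosulfate KHSO5, [K+].[O-]S(=O)(=O)OO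
Why: Shi epoxidation, in which the chiral dioxirane from the D-fructose-derived ketone epoxidises trans-disubstituted alkenes (conjugated enynes included) through a spiro transition state and should deliver oxygen to the face that gives the (2R,3R)-epoxide, so both new stereocentres are set by the catalyst while the tetrasubstituted, electron-poor ring alkene and the alkyne are left alone.

Step 12
Reactants: 16 (5R,6R)-5,6-bis[(tert-butyldimethylsilyl)oxy]-2-{[(tert-butyldimethylsilyl)oxy]methyl}-6-methyl-3-{[(2R,3R)-3-methyloxiran-2-yl]ethynyl}cyclohex-2-en-1-one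
Product: 18 (6R,7R)-6,7-dihydroxy-7-methyl-3-[(2S,3R)-3-methyloxiran-2-yl]-1,5,6,7-tetrahydro-8H-isochromen-8-one, via enynone triol 17 (not isolated)
Conditions: Bu4NF, THF, 0 °C to rt; pH 7 buffer work-up, base-washed silica
Reagents that add atoms: none
Why: fluoride cleaves the three silyl ethers and the freed C1 alkoxide adds to C3, the electrophilic terminus of the C8=O/C8a=C4a/C4≡C3 enynone (oxa-Michael addition, 6-endo-dig closure of ring B), the 5-exo mode being disfavoured because attack at C4 would leave an unstabilised vinyl anion; no stereocentre is formed or disturbed.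

Step 13
Reactants: 19 orsellinic acid (2,4-dihydroxy-6-methylbenzoic acid)
Product: 21 2,4-bis[(tert-butyldimethylsilyl)oxy]-6-methylbenzoic acid, via tris-silylated silyl ester 20 (not isolated)
Conditions: TBSCl, imidazole, DMF, rt; then AcOH/THF/H2O, rt
Reagents that add atoms: tert-butyldimethylsilyl chloride, CC(C)(C)[Si](C)(C)Cl
Why: exhaustive silylation followed by selective hydrolysis of the much more labile silyl ester leaves the free acid with both phenols masked by groups removable under buffered fluoride.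

Step 14
Reactants: 18 (6R,7R)-6,7-dihydroxy-7-methyl-3-[(2S,3R)-3-methyloxiran-2-yl]-1,5,6,7-tetrahydro-8H-isochromen-8-one; 21 2,4-bis[(tert-butyldimethylsilyl)oxy]-6-methylbenzoic acid
Product: 23 (6R,7R)-7-hydroxy-7-methyl-3-[(2S,3R)-3-methyloxiran-2-yl]-8-oxo-5,6,7,8-tetrahydro-1H-isochromen-6-yl 2,4-bis[(tert-butyldimethylsilyl)oxy]-6-methylbenzoate, via aroyl chloride 22 (not isolated)
Conditions: 21, 1-chloro-N,N,2-trimethylprop-1-en-1-amine, CH2Cl2, 0 °C to rt; then 18, DMAP, CH2Cl2, −20 to 0 °C
Reagents that add atoms: none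
Why: neutral acid chloride formation followed by DMAP-catalysed acylation (nucleophilic catalysis) should esterify the secondary C6 hydroxyl, the tertiary C7 hydroxyl next to the ketone being too hindered to compete, and C6 keeps its configuration because its C–O bond is not broken.

Step 15
Reactants: 23 (6R,7R)-7-hydroxy-7-methyl-3-[(2S,3R)-3-methyloxiran-2-yl]-8-oxo-5,6,7,8-tetrahydro-1H-isochromen-6-yl 2,4-bis[(tert-butyldimethylsilyl)oxy]-6-methylbenzoate
Product: 24 (6R,7R)-7-hydroxy-7-methyl-3-[(2S,3R)-3-methyloxiran-2-yl]-8-oxo-5,6,7,8-tetrahydro-1H-isochromen-6-yl 2,4-dihydroxy-6-methylbenzoate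
Conditions: Bu4NF/AcOH (1:1), THF, 0 °C
Reagents that add atoms: none
Why: fluoride cleavage of the two aryl silyl ethers, buffered with acetic acid so that the ester is not eliminated across C5–C6 and the epoxy enol ether meets neither strong acid nor free alkoxide.

**Compound list**

1 | pent-3-yn-1-ol | CC#CCCO | starting material
2 | pent-3-yn-1-yl acetate | CC#CCCOC(C)=O | intermediate
3 | 3,4-dioxopentyl acetate | CC(=O)C(=O)CCOC(C)=O | intermediate
4 | rac-(1R,2R)-2-hydroxy-2-methyl-3-oxocyclobutyl acetate (racemate, one enantiomer drawn) | O=C1C[C@@H](OC(C)=O)[C@@]1(C)O | intermediate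
5 | (2R,3R)-2,3-dihydroxy-2-methylcyclobutan-1-one | O=C1C[C@@H](O)[C@@]1(C)O | intermediate
6 | (2R,3R)-2,3-bis[(tert-butyldimethylsilyl)oxy]-2-methylcyclobutan-1-one | O=C1C[C@@H](O[Si](C)(C)C(C)(C)C)[C@@]1(C)O[Si](C)(C)C(C)(C)C | intermediate
7 | prop-2-yn-1-ol | C#CCO | starting material
8 | tert-butyldimethyl(prop-2-yn-1-yloxy)silane | C#CCO[Si](C)(C)C(C)(C)C | intermediate
9 | (bromoethynyl)triisopropylsilane | BrC#C[Si](C(C)C)(C(C)C)C(C)C | starting material
10 | tert-butyldimethyl{[5-(triisopropylsilyl)penta-2,4-diyn-1-yl]oxy}silane | CC(C)(C)[Si](C)(C)OCC#CC#C[Si](C(C)C)(C(C)C)C(C)C | intermediate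
11 | (5R,6R)-5,6-bis[(tert-butyldimethylsilyl)oxy]-2-{[(tert-butyldimethylsilyl)oxy]methyl}-6-methyl-3-[(triisopropylsilyl)ethynyl]cyclohex-2-en-1-one | CC(C)(C)[Si](C)(C)O[C@@H]1CC(C#C[Si](C(C)C)(C(C)C)C(C)C)=C(CO[Si](C)(C)C(C)(C)C)C(=O)[C@]1(C)O[Si](C)(C)C(C)(C)C | intermediate
12 | silver acetylide of 13 | CC(C)(C)[Si](C)(C)O[C@@H]1CC(C#C[Ag])=C(CO[Si](C)(C)C(C)(C)C)C(=O)[C@]1(C)O[Si](C)(C)C(C)(C)C | intermediate
13 | (5R,6R)-5,6-bis[(tert-butyldimethylsilyl)oxy]-2-{[(tert-butyldimethylsilyl)oxy]methyl}-3-ethynyl-6-methylcyclohex-2-en-1-one | CC(C)(C)[Si](C)(C)O[C@@H]1CC(C#C)=C(CO[Si](C)(C)C(C)(C)C)C(=O)[C@]1(C)O[Si](C)(C)C(C)(C)C | intermediate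
14 | (E)-1-bromoprop-1-ene | C/C=C/Br | starting material
15 | (5R,6R)-5,6-bis[(tert-butyldimethylsilyl)oxy]-2-{[(tert-butyldimethylsilyl)oxy]methyl}-6-methyl-3-[(3E)-pent-3-en-1-yn-1-yl]cyclohex-2-en-1-one | CC(C)(C)[Si](C)(C)O[C@@H]1CC(C#C/C=C/C)=C(CO[Si](C)(C)C(C)(C)C)C(=O)[C@]1(C)O[Si](C)(C)C(C)(C)C | intermediate
16 | (5R,6R)-5,6-bis[(tert-butyldimethylsilyl)oxy]-2-{[(tert-butyldimethylsilyl)oxy]methyl}-6-methyl-3-{[(2R,3R)-3-methyloxiran-2-yl]ethynyl}cyclohex-2-en-1-one | CC(C)(C)[Si](C)(C)O[C@@H]1CC(C#C[C@H]2O[C@@H]2C)=C(CO[Si](C)(C)C(C)(C)C)C(=O)[C@]1(C)O[Si](C)(C)C(C)(C)C | intermediate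
17 | (5R,6R)-5,6-dihydroxy-2-(hydroxymethyl)-6-methyl-3-{[(2R,3R)-3-methyloxiran-2-yl]ethynyl}cyclohex-2-en-1-one | O[C@@H]1CC(C#C[C@H]2O[C@@H]2C)=C(CO)C(=O)[C@]1(C)O | intermediate
18 | (6R,7R)-6,7-dihydroxy-7-methyl-3-[(2S,3R)-3-methyloxiran-2-yl]-1,5,6,7-tetrahydro-8H-isochromen-8-one | O[C@@H]1CC2=C(COC([C@H]3O[C@@H]3C)=C2)C(=O)[C@]1(C)O | intermediate
19 | orsellinic acid | Cc1cc(O)cc(O)c1C(=O)O | starting material
20 | tert-butyldimethylsilyl 2,4-bis[(tert-butyldimethylsilyl)oxy]-6-methylbenzoate | Cc1cc(O[Si](C)(C)C(C)(C)C)cc(O[Si](C)(C)C(C)(C)C)c1C(=O)O[Si](C)(C)C(C)(C)C | intermediate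
21 | 2,4-bis[(tert-butyldimethylsilyl)oxy]-6-methylbenzoic acid | Cc1cc(O[Si](C)(C)C(C)(C)C)cc(O[Si](C)(C)C(C)(C)C)c1C(=O)O | intermediate
22 | 2,4-bis[(tert-butyldimethylsilyl)oxy]-6-methylbenzoyl chloride | Cc1cc(O[Si](C)(C)C(C)(C)C)cc(O[Si](C)(C)C(C)(C)C)c1C(Cl)=O | intermediate
23 | (6R,7R)-7-hydroxy-7-methyl-3-[(2S,3R)-3-methyloxiran-2-yl]-8-oxo-5,6,7,8-tetrahydro-1H-isochromen-6-yl 2,4-bis[(tert-butyldimethylsilyl)oxy]-6-methylbenzoate | Cc1cc(O[Si](C)(C)C(C)(C)C)cc(O[Si](C)(C)C(C)(C)C)c1C(=O)O[C@@H]1CC2=C(COC([C@H]3O[C@@H]3C)=C2)C(=O)[C@]1(C)O | intermediate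
24 | (6R,7R)-7-hydroxy-7-methyl-3-[(2S,3R)-3-methyloxiran-2-yl]-8-oxo-5,6,7,8-tetrahydro-1H-isochromen-6-yl 2,4-dihydroxy-6-methylbenzoate | Cc1cc(O)cc(O)c1C(=O)O[C@@H]1CC2=C(COC([C@H]3O[C@@H]3C)=C2)C(=O)[C@]1(C)O | target

**Step count**

Total steps: 15. Longest linear sequence: 12 steps (1–5, 8–12, 14, 15, from pent-3-yn-1-ol).

**Steps most likely to fail**

Step 8. The diyne may oligomerise on nickel, the alkyne may insert in the reverse orientation or at the silylated triple bond, or the oxidative cyclisation may be too slow at the hindered carbonyl for the catalyst to stay productive. The fallback sets out from 8 and 6 and returns at 13; it still relies on insertion into 6 and answers only the diyne-side failures. Sonogashira coupling of 8 with vinyl bromide (Pd(PPh3)4, CuI, Et3N) should give the enyne tert-butyldimethyl(pent-4-en-2-yn-1-yloxy)silane F1. Under the nickel conditions of step 8 the conjugated vinyl group should steer C–C bond formation to the distal alkyne carbon, a control element established for 1,3-enynes with four-membered ketones, so insertion of F1 into 6 should give (5R,6R)-5,6-bis[(tert-butyldimethylsilyl)oxy]-2-{[(tert-butyldimethylsilyl)oxy]methyl}-3-ethenyl-6-methylcyclohex-2-en-1-one F2. Lemieux–Johnson cleavage (OsO4 cat., NaIO4, 2,6-lutidine, dioxane/H2O) of the monosubstituted vinyl group, which should react ahead of the tetrasubstituted electron-poor ring alkene, would give (4R,5R)-4,5-bis[(tert-butyldimethylsilyl)oxy]-2-{[(tert-butyldimethylsilyl)oxy]methyl}-4-methyl-3-oxocyclohex-1-ene-1-carbaldehyde F3. Seyferth–Gilbert homologation with dimethyl (1-diazo-2-oxopropyl)phosphonate and K2CO3 in MeOH then gives 13.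

Step 12. Ring B may close in the 5-exo mode or not at all under fluoride, and the tertiary silyl ether may be cleaved too slowly for a clean one-pot run. The fallback sets out from 16 and returns at 18. Buffered desilylation (Bu4NF/AcOH, THF) would give the triol 17, this time isolated. Iodocyclisation (I2, NaHCO3, MeCN, 0 °C), an electrophile-triggered 6-endo-dig closure that places oxygen on the alkyne carbon remote from the electron-poor ring, should give (6R,7R)-6,7-dihydroxy-4-iodo-7-methyl-3-[(2S,3R)-3-methyloxiran-2-yl]-1,5,6,7-tetrahydro-8H-isochromen-8-one F4. Radical hydrodeiodination (Bu3SnH, Et3B, air, toluene, 0 °C) then gives 18; a palladium-catalysed reduction is avoided because the product is an alkenyl epoxide.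

Step 14. Acyl transfer from a doubly ortho-substituted aroyl chloride to a hindered secondary alcohol may be slow, and amine-induced elimination of the new ester across C5–C6 may compete. The fallback sets out from 18 and returns at 24, so step 15 is not needed. It builds the arene on the ester oxygen instead of transferring it. Purchased 2,2,6-trimethyl-4H-1,3-dioxin-4-one is acetylated at its dienolate terminus (LiN(SiMe3)2, THF, −78 °C, then acetyl chloride) to 2,2-dimethyl-6-(2-oxopropyl)-4H-1,3-dioxin-4-one F5. The dianion of F5 (LiN(iPr)2, 2 equiv) is acetylated with N-methoxy-N-methylacetamide to 6-(2,4-dioxopentyl)-2,2-dimethyl-4H-1,3-dioxin-4-one F6. Heating F6 with 18 in toluene at about 100 °C releases an acylketene that the C6 hydroxyl should trap as (6R,7R)-7-hydroxy-7-methyl-3-[(2S,3R)-3-methyloxiran-2-yl]-8-oxo-5,6,7,8-tetrahydro-1H-isochromen-6-yl 3,5,7-trioxooctanoate F7. Brief treatment with a mild base (Cs2CO3, MeOH, 0 °C) and then acetic acid closes the C2–C7 aldol bond of the trioxooctanoate and dehydrates it (biomimetic resorcylate aromatisation) to the orsellinate 24. The substrate is sensitive to both base and acid, so this aromatisation carries its own risk.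

Further compounds
F1 | step 8 | tert-butyldimethyl(pent-4-en-2-yn-1-yloxy)silane | C=CC#CCO[Si](C)(C)C(C)(C)C
F2 | step 8 | (5R,6R)-5,6-bis[(tert-butyldimethylsilyl)oxy]-2-{[(tert-butyldimethylsilyl)oxy]methyl}-3-ethenyl-6-methylcyclohex-2-en-1-one | CC(C)(C)[Si](C)(C)O[C@@H]1CC(C=C)=C(CO[Si](C)(C)C(C)(C)C)C(=O)[C@]1(C)O[Si](C)(C)C(C)(C)C
F3 | step 8 | (4R,5R)-4,5-bis[(tert-butyldimethylsilyl)oxy]-2-{[(tert-butyldimethylsilyl)oxy]methyl}-4-methyl-3-oxocyclohex-1-ene-1-carbaldehyde | CC(C)(C)[Si](C)(C)O[C@@H]1CC(C=O)=C(CO[Si](C)(C)C(C)(C)C)C(=O)[C@]1(C)O[Si](C)(C)C(C)(C)C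
F4 | step 12 | (6R,7R)-6,7-dihydroxy-4-iodo-7-methyl-3-[(2S,3R)-3-methyloxiran-2-yl]-1,5,6,7-tetrahydro-8H-isochromen-8-one | O[C@@H]1CC2=C(COC([C@H]3O[C@@H]3C)=C2I)C(=O)[C@]1(C)O
F5 | step 14 | 2,2-dimethyl-6-(2-oxopropyl)-4H-1,3-dioxin-4-one | CC(=O)CC1=CC(=O)OC(C)(C)O1
F6 | step 14 | 6-(2,4-dioxopentyl)-2,2-dimethyl-4H-1,3-dioxin-4-one | CC(=O)CC(=O)CC1=CC(=O)OC(C)(C)O1
F7 | step 14 | (6R,7R)-7-hydroxy-7-methyl-3-[(2S,3R)-3-methyloxiran-2-yl]-8-oxo-5,6,7,8-tetrahydro-1H-isochromen-6-yl 3,5,7-trioxooctanoate | CC(=O)CC(=O)CC(=O)CC(=O)O[C@@H]1CC2=C(COC([C@H]3O[C@@H]3C)=C2)C(=O)[C@]1(C)O
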